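**Retrosynthetic overview**
- The target is the triacontanoate ester of tyrosol. Its one ring is a benzene ring with OH on C1 and the CH2CH2O-acyl chain on C4 (para). This 1,4-pattern maps onto a 4-substituted cyclohex-2-enone whose carbonyl oxygen becomes the phenol oxygen.
- Last disconnection: the arene comes from 2-(4-oxocyclohex-2-en-1-yl)ethyl triacontanoate by loss of two hydrogens (aerobic dehydrogenation), so the arene is never oxygenated separately.
- Key disconnection: the six-membered carbocycle (the only ring, closed once) is cut at C4–C5 and C2–C3 into 4-oxobutyl triacontanoate (C3, C4 and the side chain) and methyl vinyl ketone (C1, C2, C5, C6).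
- The aldehyde comes from triacontanoic acid and butane-1,4-diol (acid chloride, monoacylation, oxidation). The ester is installed first so that no free hydroxyl ever sits beside the enone.

Key step: step 4

Remark: the target has no stereocentre; the ring stereocentre created in the annulation is racemic and is erased on aromatisation. The C30 intermediates are waxy, so warm toluene, THF or CH2Cl2 is assumed throughout.

**Step 1**
Reactants: 1 triacontanoic acid
Product: 2 triacontanoyl chloride
Conditions: SOCl2 (3 equiv), DMF (cat.), toluene, 70 °C; evaporate with toluene
Reagents that add atoms: thionyl chloride, O=S(Cl)Cl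
Why: Standard conversion of a carboxylic acid into its acid chloride through the chlorosulfite (DMF-catalysed), driven by loss of gaseous by-products; the crude chloride is used directly.

**Step 2**
Reactants: 2 triacontanoyl chloride; 3 butane-1,4-diol
Product: 4 4-hydroxybutyl triacontanoate
Conditions: 3 (10 equiv), pyridine (1.5 equiv), THF, 25 to 40 °C, slow addition of 2
Reagents that add atoms: none
Why: Nucleophilic acyl substitution (O-acylation); a tenfold excess of the symmetrical diol and slow addition of the chloride should favour the monoester statistically, and the water-soluble excess diol is washed out.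

**Step 3**
Reactants: 4 4-hydroxybutyl triacontanoate
Product: 5 4-oxobutyl triacontanoate
Conditions: Dess–Martin periodinane (1.3 equiv), CH2Cl2, 25 to 35 °C
Reagents that add atoms: none
Why: Dess–Martin oxidation of a primary alcohol stops cleanly at the aldehyde under neutral, anhydrous conditions that leave the ester untouched; the aldehyde is used promptly.

**Step 4**
Reactants: 5 4-oxobutyl triacontanoate; 6 methyl vinyl ketone
Product: 9 2-(4-oxocyclohex-2-en-1-yl)ethyl triacontanoate (racemic), via 3-formyl-6-oxoheptyl triacontanoate 7 (not isolated), via 2-(2-hydroxy-4-oxocyclohexyl)ethyl triacontanoate 8 (not isolated)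
Conditions: 6 (1.5 equiv), Et2NH (0.3 equiv), toluene, 40 °C; strip volatiles; pTsOH·H2O (0.2 equiv), toluene, reflux, Dean–Stark
Reagents that add atoms: none
Why: Robinson annulation in its enamine form: Et2NH condenses with the aldehyde of 5 to an enamine whose β-carbon (the former α-carbon of the aldehyde) adds to the terminal CH2 of 6, and hydrolysis releases the 1,5-keto-aldehyde 7 with the first new C–C bond (C4–C5). Under pTsOH the methyl ketone enolises towards its CH3 and that carbon attacks the formyl carbon in a 6-(enolendo)-exo-trig aldol closure, allowed for six-membered rings, to give ketol 8; loss of water, driven by azeotropic removal and by conjugation, gives enone 9 with the second new C–C bond (C2–C3). The closest known reaction type is the secondary-amine-catalysed Michael addition of aliphatic aldehydes to methyl vinyl ketone followed by aldol cyclodehydration to 4-substituted cyclohex-2-enones. The ring stereocentre at C4 is formed without control (achiral amine, racemic) and the carbinol centre of 8 is lost on dehydration, which is harmless because C4 becomes an sp2 arene carbon in step 5. The step needs regiocontrol (side chain at C4) and chemoselectivity for the ester: only the aldehyde forms the enamine donor, and every alternative aldol closure would give a four-membered ring, so closure from the methyl carbon onto the aldehyde is the only productive path. The ester is spared because no hydroxide or alkoxide is present and its oxygen sits γ to the formyl group, so β-elimination cannot occur.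

**Step 5**
Reactants: 9 2-(4-oxocyclohex-2-en-1-yl)ethyl triacontanoate (racemic)
Product: 10 basalethanolide B, 2-(4-hydroxyphenyl)ethyl triacontanoate
Conditions: Pd(O2CCF3)2 (5 mol%), 2-(dimethylamino)pyridine (10 mol%), pTsOH·H2O (20 mol%), O2 (1 atm), DMSO, 80 °C
Reagents that add atoms: none
Why: Aerobic dehydrogenation of a cyclohexenone catalysed by divalent palladium: α-palladation at C6 gives a palladium enolate, β-hydride elimination gives the cyclohexa-2,5-dienone, which carries H at C4 and tautomerises to the phenol, while O2 returns the reduced palladium (hydride or zerovalent palladium) to divalent palladium; the ester and the saturated chain are inert.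

**Compound list**
1 | triacontanoic acid | CCCCCCCCCCCCCCCCCCCCCCCCCCCCCC(=O)O | starting material
2 | triacontanoyl chloride | CCCCCCCCCCCCCCCCCCCCCCCCCCCCCC(=O)Cl | intermediate
3 | butane-1,4-diol | OCCCCO | starting material
4 | 4-hydroxybutyl triacontanoate | CCCCCCCCCCCCCCCCCCCCCCCCCCCCCC(=O)OCCCCO | intermediate
5 | 4-oxobutyl triacontanoate | CCCCCCCCCCCCCCCCCCCCCCCCCCCCCC(=O)OCCCC=O | intermediate
6 | methyl vinyl ketone (but-3-en-2-one) | CC(=O)C=C | starting material
7 | 3-formyl-6-oxoheptyl triacontanoate (racemic keto-aldehyde) | CCCCCCCCCCCCCCCCCCCCCCCCCCCCCC(=O)OCCC(C=O)CCC(C)=O | intermediate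
8 | 2-(2-hydroxy-4-oxocyclohexyl)ethyl triacontanoate (racemic, mixture of diastereomers) | CCCCCCCCCCCCCCCCCCCCCCCCCCCCCC(=O)OCCC1CCC(=O)CC1O | intermediate
9 | 2-(4-oxocyclohex-2-en-1-yl)ethyl triacontanoate (racemic) | CCCCCCCCCCCCCCCCCCCCCCCCCCCCCC(=O)OCCC1CCC(=O)C=C1 | intermediate
10 | basalethanolide B, 2-(4-hydroxyphenyl)ethyl triacontanoate | CCCCCCCCCCCCCCCCCCCCCCCCCCCCCC(=O)OCCc1ccc(O)cc1 | target

**Total step count:** 5
**Longest linear sequence:** 5 steps (from triacontanoic acid 1)

**Steps most likely to fail**

Step 4 (key step). With a waxy aldehyde in dilute solution, enamine turnover may be slow. Self-aldol condensation of the aldehyde, oligomerisation of the enone or a second Michael addition could then compete with formation of the keto-aldehyde.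
Fallback: the donor is made stoichiometrically and separately, so that no free aldehyde is present when the C–C bond forms. The fallback sets out from 5. Condensation with piperidine over 4 Å molecular sieves in toluene should give the enamine (E)-4-(piperidin-1-yl)but-3-en-1-yl triacontanoate F1. F1 is treated with methyl vinyl ketone 6 in toluene and should give the cycloadduct 2-[6-methyl-2-(piperidin-1-yl)-3,4-dihydro-2H-pyran-3-yl]ethyl triacontanoate F2. Warming F2 in AcOH/NaOAc/H2O hydrolyses the aminal and comes back to the route at 7, which closes through 8 to 9 in the same buffer or under the acid conditions of step 4.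

Step 5. The long-chain substrate may dissolve poorly in DMSO, and the catalyst may be lost by aggregation to palladium metal, so that the dehydrogenation stalls before reaching the phenol.
Fallback: a two-stage, metal-free aromatisation that sets out from 9. Soft enolisation with trimethylsilyl trifluoromethanesulfonate and Et3N in CH2Cl2 at 0 °C should give the silyl dienol ether 2-{4-[(trimethylsilyl)oxy]cyclohexa-2,4-dien-1-yl}ethyl triacontanoate F3. Dehydrogenation of F3 with 2,3-dichloro-5,6-dicyano-1,4-benzoquinone in toluene should give the aryl silyl ether 2-{4-[(trimethylsilyl)oxy]phenyl}ethyl triacontanoate F4. Mild aqueous acid on work-up removes the silyl group and comes back to the route at 10.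

Step 2. Over-acylation to the bis-ester may occur, followed by a difficult separation of two waxy esters.
Fallback: a mono-protected diol that can be acylated only once, setting out from 2. Acylation of 4-(benzyloxy)butan-1-ol with 2 (pyridine, THF) should give 4-(benzyloxy)butyl triacontanoate F5. Hydrogenolysis of F5 (H2, 10% Pd/C, THF/EtOAc, 40 °C) removes the benzyl group without touching the ester and comes back to the route at 4.

**Further compounds**
F1 | step 4 | (E)-4-(piperidin-1-yl)but-3-en-1-yl triacontanoate | CCCCCCCCCCCCCCCCCCCCCCCCCCCCCC(=O)OCC/C=C/N1CCCCC1
F2 | step 4 | 2-[6-methyl-2-(piperidin-1-yl)-3,4-dihydro-2H-pyran-3-yl]ethyl triacontanoate (mixture of diastereomers) | CCCCCCCCCCCCCCCCCCCCCCCCCCCCCC(=O)OCCC1CC=C(C)OC1N2CCCCC2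
F3 | step 5 | 2-{4-[(trimethylsilyl)oxy]cyclohexa-2,4-dien-1-yl}ethyl triacontanoate (racemic) | CCCCCCCCCCCCCCCCCCCCCCCCCCCCCC(=O)OCCC1CC=C(O[Si](C)(C)C)C=C1
F4 | step 5 | 2-{4-[(trimethylsilyl)oxy]phenyl}ethyl triacontanoate | CCCCCCCCCCCCCCCCCCCCCCCCCCCCCC(=O)OCCc1ccc(O[Si](C)(C)C)cc1
F5 | step 2 | 4-(benzyloxy)butyl triacontanoate | CCCCCCCCCCCCCCCCCCCCCCCCCCCCCC(=O)OCCCCOCc1ccccc1
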